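Z is the ring we want from D, and one D molecule meets forks: it closes to Z, joins a second D as D2, or takes J to give D.J.

the same everywhere: D 0.40 M; J 0.0800 M; time 20 h
- dusk: temperature 50 °C
- noon: temperature 35 °C
- winter: temperature 5 °C
- autumn: temperature 20 °C

    D → Z (k1 = 0.029 min⁻¹, Ea1 = 80.0 kJ mol⁻¹)
    2 D → D2 (k2 = 0.018 M⁻¹ min⁻¹, Ea2 = 70.0 kJ mol⁻¹)
    D + Z ⇌ D.Z, settled at all times (K3 = 1.6 M⁻¹, ΔH3 = 9.00 kJ mol⁻¹)
    D + J → D.J (k4 = 0.80 M⁻¹ min⁻¹, Ea4 = 43.0 kJ mol⁻¹)
    (constants at 5 °C)

- percentages count the D that a species holds: one D2 or D.Z counts as two
- Z is meant together with its D.Z
- where a step has two of a species, its rate is k times that concentration squared, and two are used at each turn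
- constants are those at 5 °C; use the activation energies and enthalpies for any other temperature
- in an amount of Z, one D.Z counts as one Z

- the flask with the highest amount of Z, in percent of the D charged ("all alike" if they lie within 1.5 percentage points) (dusk / noon / winter / autumn / all alike)
- final Z, as a percentage of the D charged, in dusk
- final Z, as a percentage of the D charged, in noon
- final Z, as a percentage of the D charged, in winter
- final Z, as a percentage of the D charged, in autumn

Two views stand against each other. The first treats J as a reagent that is simply used up. At the start in winter, the J step takes D about twice as fast as ring closure, so on this view D.J claims 20.0% of the D at any temperature. The remaining D then splits between ring and dimer. If x is the dimer's rate of D loss over the ring's at the concentration of that remainder, the ring's share (its selectivity) works out as ln(1 + x)/x. I reckon this view by hand: x is 0.397 in winter and 0.218 at dusk, which gives Z of 67.4% and 72.4%.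

The forecast holds the second view, that in the hot flask “ring closure also competes better with J”. It names dusk as the best flask, with 79% of Z at dusk, 73.7% at noon, 66% in winter and 69.8% in autumn.

One quantity tells the views apart. The ring constant over the J constant is 0.0362 M at 5 °C; call it the even level of J, the concentration of J at which a D molecule is as likely to meet J as to close. Within one flask at its constant temperature, J falls at a constant times free D times J, and Z, its D.Z counted, grows at a constant times free D. So the fraction of J left is exp(−Z/even level), with Z as the concentration made, whatever course D takes. In winter the level lies below the charge of J, 0.0800 M, and the first view's Z leaves 0.0591% of J, so that view stands there. At dusk the level is 0.336 M, above the charge, and the same reckoning leaves 42.3% of J, which contradicts the view's own premise. Giving the unused J's share back leaves 0.354 M of D for ring and dimer, and my dusk figure becomes 79.3%, close to the forecast's. In winter mine stays above the forecast's.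

The simulation gives 79.2% of Z at dusk, 74.0% at noon, 67.8% in winter and 70.0% in autumn, so dusk leads, as the forecast said. The first view falls 6.8 percentage points short at dusk, where 39.0% of J remains. Winter is its region, with J down to 0.0565% and D.J at 20.0%. In winter the dimer step had half its turnover by 0.129 h and ring closure by 0.371 h. The J step there had >99.9% of its turnover behind it by 4.00 h. The even level and winter's simulated Z give 0.0565% of J left, and noon, with a level of 0.172 M, gives 17.9%, against 17.9% standing in that flask.

(The constants belong to no real substance; no experiment stands behind them.)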